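**Retrosynthetic overview**

- The route rests on the C15=C15' double bond at the centre of the C40 polyene. On each side lies a C20 retinoid half, and the halves differ only by the oleate on C3 of ring A. A Wittig cut there gives a retinyl ylide (ring B half) and (3R)-3-oleoyloxyretinal (ring A half).
- The aldehyde goes back to (3R)-3-hydroxyretinal, with the oleate put on last. That comes from an ethyl retinoate joined at C6–C7 by Stille coupling of a ring A enol triflate with a C11 tetraenylstannane (C11=C12 by Horner–Wadsworth–Emmons).
- C3 is set early: ketoisophorone to (6R)-levodione (ene-reductase), then to (4R,6R)-actinol (hydrogenation). The phosphonium salt comes in one step from retinyl acetate.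
- No ring is formed in the route: ring A is bought as ketoisophorone and ring B as retinyl acetate.

Key step: step 14

Remark: carotenoid numbering is used (ring carbons C1–C6, chain C7–C15, primed locants for the unsubstituted half); the target is read as all-E in the polyene, 3R in ring A and 9Z in the oleate, and every polyene is handled under argon in dim light.

**Route**

Step 1
Reactants: 1 ketoisophorone (2,6,6-trimethylcyclohex-2-ene-1,4-dione)
Product: 2 (6R)-levodione, (6R)-2,2,6-trimethylcyclohexane-1,4-dione
Conditions: ene-reductase OYE2, NADP+ (cat.), glucose dehydrogenase, D-glucose, KH2PO4/K2HPO4 buffer pH 6.5, 30 °C; prompt extraction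
Reagents that add atoms: none
Why: Biocatalytic conjugate reduction by an old yellow enzyme: the flavoprotein should reduce the ring C=C bond with hydride from NADPH (recycled by glucose/glucose dehydrogenase) and its active site should set the methyl-bearing carbon as 6R, while the slightly acidic buffer and quick extraction limit enolisation of this α-stereocentre.

Step 2
Reactants: 2 (6R)-levodione
Product: 3 (4R,6R)-actinol, trans-(4R,6R)-4-hydroxy-2,2,6-trimethylcyclohexan-1-one
Conditions: H2 (5 bar), neutral-washed Raney Ni, MeOH, 25 °C; recrystallisation from diisopropyl ether/hexane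
Reagents that add atoms: none
Why: Heterogeneous ketone hydrogenation: the C4 carbonyl is far less hindered than C1 (flanked by the quaternary C2 and the C6 methine) and hydrogen should add from the face away from the axial C2 methyl, so the 6R centre relays the 4R configuration (trans alcohol), and crystallisation should remove the cis alcohol.

Step 3
Reactants: 3 (4R,6R)-actinol
Product: 4 (4R,6R)-4-[(tert-butyldimethylsilyl)oxy]-2,2,6-trimethylcyclohexan-1-one
Conditions: TBSCl, imidazole, DMF, 25 °C
Reagents that add atoms: tert-butyldimethylsilyl chloride, CC(C)(C)[Si](C)(C)Cl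
Why: Imidazole-promoted silylation of an unhindered secondary alcohol, which leaves the hindered ketone and both stereocentres untouched.

Step 4
Reactants: 4 (4R,6R)-4-[(tert-butyldimethylsilyl)oxy]-2,2,6-trimethylcyclohexan-1-one
Product: 6 (4R)-4-[(tert-butyldimethylsilyl)oxy]-2,6,6-trimethylcyclohex-1-en-1-yl trifluoromethanesulfonate, via lithium enolate 5 (not isolated)
Conditions: LiN(iPr)2, THF, −78 → 0 °C; PhNTf2, −78 → 25 °C
Reagents that add atoms: N-phenylbis(trifluoromethanesulfonimide), O=S(=O)(N(c1ccccc1)S(=O)(=O)C(F)(F)F)C(F)(F)F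
Why: Enol triflate formation: C2 is quaternary, so the amide base can only remove the C6 hydrogen and gives one tetrasubstituted enolate that PhNTf2 sulfonylates on oxygen; the C6 centre is given up here and the silyloxy carbon, γ to the carbonyl and therefore safe from elimination, keeps its R configuration.

Step 5
Reactants: 7 (E)-3-methylpent-2-en-4-yn-1-ol
Product: 8 (2E,4E)-3-methyl-5-(tributylstannyl)penta-2,4-dien-1-ol
Conditions: Bu3SnH, PdCl2(PPh3)2 (cat.), THF, 0 °C
Reagents that add atoms: tributyltin hydride, CCCC[SnH](CCCC)CCCC
Why: Palladium-catalysed hydrostannation of a terminal alkyne: syn addition of Sn–H with tin at the terminal carbon should give the E-vinylstannane, the internal regioisomer being removed by chromatography on triethylamine-deactivated silica.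

Step 6
Reactants: 8 (2E,4E)-3-methyl-5-(tributylstannyl)penta-2,4-dien-1-ol
Product: 9 (2E,4E)-3-methyl-5-(tributylstannyl)penta-2,4-dienal
Conditions: activated MnO2, CH2Cl2, 25 °C
Reagents that add atoms: none
Why: MnO2 oxidation of a primary allylic alcohol to the enal, a neutral heterogeneous oxidation that vinylstannanes tolerate and that does not scramble the alkene geometry.

Step 7
Reactants: 9 (2E,4E)-3-methyl-5-(tributylstannyl)penta-2,4-dienal; 10 ethyl (E)-4-(diethoxyphosphoryl)-3-methylbut-2-enoate (triethyl 3-methyl-4-phosphonocrotonate)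
Product: 12 ethyl (2E,4E,6E,8E)-3,7-dimethyl-9-(tributylstannyl)nona-2,4,6,8-tetraenoate, via lithiated phosphonate 11 (not isolated)
Conditions: 10, LiN(SiMe3)2, THF/DMPU, −78 °C; then 9, −78 → 0 °C
Reagents that add atoms: none
Why: Horner–Wadsworth–Emmons olefination: the vinylogous phosphonate anion should attack the aldehyde through the carbon next to phosphorus and eliminate diethyl phosphate to give the new E disubstituted alkene (later C11=C12), with the conjugated 2E ester geometry favoured and any 2Z isomer removed by chromatography.

Step 8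
Reactants: 6 (4R)-4-[(tert-butyldimethylsilyl)oxy]-2,6,6-trimethylcyclohex-1-en-1-yl trifluoromethanesulfonate; 12 ethyl (2E,4E,6E,8E)-3,7-dimethyl-9-(tributylstannyl)nona-2,4,6,8-tetraenoate
Product: 13 ethyl (3R)-3-[(tert-butyldimethylsilyl)oxy]-all-trans-retinoate
Conditions: Pd2(dba)3 (cat.), AsPh3, NMP, 60 °C, Ar, dark
Reagents that add atoms: none
Why: Stille coupling: zerovalent palladium inserts into the C6–OTf bond, the alkenyl group is transferred from tin with retention of its E geometry and reductive elimination forms the C6–C7 bond, the weakly bound arsine ligand in a polar solvent being the known remedy for slow transmetalation at hindered enol triflates.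

Step 9
Reactants: 13 ethyl (3R)-3-[(tert-butyldimethylsilyl)oxy]-all-trans-retinoate
Product: 14 (3R)-3-[(tert-butyldimethylsilyl)oxy]-all-trans-retinol
Conditions: i-Bu2AlH, CH2Cl2, −78 °C; aq. potassium sodium tartrate
Reagents that add atoms: none
Why: Hydride reduction of a conjugated ester with i-Bu2AlH, which at low temperature should give the allylic alcohol by 1,2-reduction only and leave the silyl ether and the polyene alone.

Step 10
Reactants: 14 (3R)-3-[(tert-butyldimethylsilyl)oxy]-all-trans-retinol
Product: 15 (3R)-3-hydroxy-all-trans-retinol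
Conditions: Bu4NF, THF, 25 °C
Reagents that add atoms: none
Why: Fluoride-mediated cleavage of the silyl ether, driven by the strong Si–F bond and done at the alcohol stage, where no base-sensitive aldehyde is present; the C3–O bond is not broken, so the configuration is kept.

Step 11
Reactants: 15 (3R)-3-hydroxy-all-trans-retinol
Product: 16 (3R)-3-hydroxy-all-trans-retinal
Conditions: activated MnO2, CH2Cl2, 25 °C, dark
Reagents that add atoms: none
Why: Chemoselective MnO2 oxidation: only the allylic C15 alcohol is activated for this oxidant, whereas the C3 alcohol is homoallylic and should stay untouched.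

Step 12
Reactants: 16 (3R)-3-hydroxy-all-trans-retinal; 17 oleic acid ((9Z)-octadec-9-enoic acid)
Product: 18 (3R)-3-oleoyloxy-all-trans-retinal
Conditions: DCC, DMAP (cat.), CH2Cl2, 0 → 25 °C, dark
Reagents that add atoms: none
Why: Steglich esterification: the O-acylisourea of oleic acid passes its acyl group through the acylpyridinium ion to the C3 hydroxyl, with retention at C3 because only the O–H bond reacts, under neutral conditions that spare the polyenal and the 9Z alkene.

Step 13
Reactants: 19 all-trans-retinyl acetate
Product: 20 all-trans-retinyltriphenylphosphonium bromide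
Conditions: PPh3·HBr, MeOH, 25 °C, dark
Reagents that add atoms: triphenylphosphine hydrobromide, Br.c1ccc(cc1)P(c1ccccc1)c1ccccc1
Why: Phosphonium salt formation by an SN1-type substitution: acid ionises the allylic acetate to the delocalised retinyl cation, which triphenylphosphine should capture at the unhindered terminal carbon C15 with the conjugated all-E pentaene restored.

Step 14
Reactants: 20 all-trans-retinyltriphenylphosphonium bromide; 18 (3R)-3-oleoyloxy-all-trans-retinal
Product: 23 (3R)-β-cryptoxanthin oleate (all-E target CNP0152321.1), via retinylidenetriphenylphosphorane 21 (not isolated), via 15-cis-β-cryptoxanthin oleate 22 (not isolated)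
Conditions: 20 (slight excess), NaN(SiMe3)2 (slight deficit to 20), THF, −78 °C; then 18, −78 → 0 °C; aqueous work-up; n-heptane, 85 °C, Ar, dark; chromatography on deactivated silica, then low-temperature crystallisation
Reagents that add atoms: none
Why: Wittig olefination: the amide base removes a C15' proton of 20 to give the polyene-conjugated ylide 21, whose C15' carbon adds to the aldehyde carbon C15 of 18, and the oxaphosphetane collapses with loss of Ph3PO to form the C15=C15' double bond. The closest known reaction type is the Wittig condensation of a retinyl phosphonium salt with retinal to β-carotene, here with one half carrying the C3 oleate. No ring is closed and no stereocentre is made; the 3R centre in ring A lies far from the reacting carbon and is not touched. Cross-selectivity follows from the roles alone, since only 20 can form an ylide and only 18 has an aldehyde, and selectivity for the aldehyde over the oleate ester is secured by consuming the non-nucleophilic base in forming 21 before 18 is added at low temperature. The new alkene should form as an E/Z mixture, but the 15-cis isomer 22 is an unhindered disubstituted cis bond inside a long polyene and should isomerise to the all-E compound on warming in heptane, while the isolated 9Z alkene of the oleate has no such low-barrier path and keeps its geometry.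

**Compound list**

1 | ketoisophorone (2,6,6-trimethylcyclohex-2-ene-1,4-dione) | CC1=CC(=O)CC(C)(C)C1=O | starting material
2 | (6R)-levodione, (6R)-2,2,6-trimethylcyclohexane-1,4-dione | C[C@@H]1CC(=O)CC(C)(C)C1=O | intermediate
3 | (4R,6R)-actinol, (4R,6R)-4-hydroxy-2,2,6-trimethylcyclohexan-1-one | O[C@@H]1C[C@@H](C)C(=O)C(C)(C)C1 | intermediate
4 | (4R,6R)-4-[(tert-butyldimethylsilyl)oxy]-2,2,6-trimethylcyclohexan-1-one | CC(C)(C)[Si](C)(C)O[C@@H]1C[C@@H](C)C(=O)C(C)(C)C1 | intermediate
5 | lithium (4R)-4-[(tert-butyldimethylsilyl)oxy]-2,6,6-trimethylcyclohex-1-en-1-olate | CC(C)(C)[Si](C)(C)O[C@@H]1CC(C)=C([O-])C(C)(C)C1.[Li+] | intermediate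
6 | (4R)-4-[(tert-butyldimethylsilyl)oxy]-2,6,6-trimethylcyclohex-1-en-1-yl trifluoromethanesulfonate | CC(C)(C)[Si](C)(C)O[C@@H]1CC(C)=C(OS(=O)(=O)C(F)(F)F)C(C)(C)C1 | intermediate
7 | (E)-3-methylpent-2-en-4-yn-1-ol | C#C/C(C)=C/CO | starting material
8 | (2E,4E)-3-methyl-5-(tributylstannyl)penta-2,4-dien-1-ol | CCCC[Sn](CCCC)(CCCC)/C=C/C(C)=C/CO | intermediate
9 | (2E,4E)-3-methyl-5-(tributylstannyl)penta-2,4-dienal | CCCC[Sn](CCCC)(CCCC)/C=C/C(C)=C/C=O | intermediate
10 | ethyl (E)-4-(diethoxyphosphoryl)-3-methylbut-2-enoate | CCOC(=O)/C=C(C)/CP(=O)(OCC)OCC | starting material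
11 | lithium salt of 10, deprotonated at the carbon next to phosphorus | CCOC(=O)/C=C(C)/[CH-]P(=O)(OCC)OCC.[Li+] | intermediate
12 | ethyl (2E,4E,6E,8E)-3,7-dimethyl-9-(tributylstannyl)nona-2,4,6,8-tetraenoate | CCCC[Sn](CCCC)(CCCC)/C=C/C(C)=C/C=C/C(C)=C/C(=O)OCC | intermediate
13 | ethyl (3R)-3-[(tert-butyldimethylsilyl)oxy]-all-trans-retinoate | CC(C)(C)[Si](C)(C)O[C@@H]1CC(C)=C(/C=C/C(C)=C/C=C/C(C)=C/C(=O)OCC)C(C)(C)C1 | intermediate
14 | (3R)-3-[(tert-butyldimethylsilyl)oxy]-all-trans-retinol | CC(C)(C)[Si](C)(C)O[C@@H]1CC(C)=C(/C=C/C(C)=C/C=C/C(C)=C/CO)C(C)(C)C1 | intermediate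
15 | (3R)-3-hydroxy-all-trans-retinol | O[C@@H]1CC(C)=C(/C=C/C(C)=C/C=C/C(C)=C/CO)C(C)(C)C1 | intermediate
16 | (3R)-3-hydroxy-all-trans-retinal | O[C@@H]1CC(C)=C(/C=C/C(C)=C/C=C/C(C)=C/C=O)C(C)(C)C1 | intermediate
17 | oleic acid, (9Z)-octadec-9-enoic acid | CCCCCCCC/C=C\CCCCCCCC(=O)O | starting material
18 | (3R)-3-oleoyloxy-all-trans-retinal | CCCCCCCC/C=C\CCCCCCCC(=O)O[C@@H]1CC(C)=C(/C=C/C(C)=C/C=C/C(C)=C/C=O)C(C)(C)C1 | intermediate
19 | all-trans-retinyl acetate | CC(=O)OC/C=C(C)/C=C/C=C(C)/C=C/C1=C(C)CCCC1(C)C | starting material
20 | all-trans-retinyltriphenylphosphonium bromide | CC1=C(/C=C/C(C)=C/C=C/C(C)=C/C[P+](c2ccccc2)(c2ccccc2)c2ccccc2)C(C)(C)CCC1.[Br-] | intermediate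
21 | retinylidenetriphenylphosphorane | CC1=C(/C=C/C(C)=C/C=C/C(C)=C/C=P(c2ccccc2)(c2ccccc2)c2ccccc2)C(C)(C)CCC1 | intermediate
22 | (3R)-15-cis-β-cryptoxanthin oleate | CCCCCCCC/C=C\CCCCCCCC(=O)O[C@@H]1CC(C)=C(/C=C/C(C)=C/C=C/C(C)=C/C=C\C=C(C)\C=C\C=C(C)\C=C\C2=C(C)CCCC2(C)C)C(C)(C)C1 | intermediate
23 | (3R)-β-cryptoxanthin oleate, all-E (CNP0152321.1) | CCCCCCCC/C=C\CCCCCCCC(=O)O[C@@H]1CC(C)=C(/C=C/C(C)=C/C=C/C(C)=C/C=C/C=C(C)/C=C/C=C(C)/C=C/C2=C(C)CCCC2(C)C)C(C)(C)C1 | target

**Step count**

Total: 14 steps. Longest linear sequence: 10 steps (steps 1–4, 8–12 and 14, from ketoisophorone).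

**Steps most likely to fail**

1. Step 14 (Wittig coupling). The ylide may act as a base instead of a nucleophile (γ-deprotonation of the polyenal, attack on the ester). Isomer mixtures at several bonds may also prove inseparable from a waxy ester that does not crystallise well. Fallback: move the esterification behind the coupling. It sets out from hydroxy aldehyde 16 and salt 20. These are condensed under the neutral epoxide variant of the Wittig reaction (1,2-epoxybutane, EtOH, reflux, where bromide opens the epoxide and the alkoxide formed deprotonates the salt) to give (3R)-β-cryptoxanthin F1. This hydroxy carotenoid should crystallise, so heating and crystallisation should deliver the all-E isomer. Steglich esterification of F1 with oleic acid 17 (DCC, DMAP, CH2Cl2) comes back to the route at target 23.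

2. Step 8 (Stille coupling). Transfer of the alkenyl group to palladium at the tetrasubstituted, doubly flanked C6 may be slow. Protodestannylation, homocoupling and E/Z scrambling of the long tetraenylstannane could then take over. Fallback: shorten the tin partner and build the chain afterwards. It sets out from triflate 6 and stannyl dienol 8, which is more robust and can be used in excess. Their coupling with the same palladium/arsine system should give (2E,4E)-5-[(4R)-4-[(tert-butyldimethylsilyl)oxy]-2,6,6-trimethylcyclohex-1-en-1-yl]-3-methylpenta-2,4-dien-1-ol F2. MnO2 oxidation gives (2E,4E)-5-[(4R)-4-[(tert-butyldimethylsilyl)oxy]-2,6,6-trimethylcyclohex-1-en-1-yl]-3-methylpenta-2,4-dienal F3. Horner–Wadsworth–Emmons olefination of F3 with anion 11 of phosphonate 10 forms C11=C12 and comes back to the route at ester 13.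

3. Step 2 (reduction of the C4 ketone). Facial selectivity in the hydrogenation may be poor, and any cis alcohol carried forward would end as the 3S enantiomer once C6 becomes sp2 in step 4. Fallback: correct the configuration by inversion and do not rely on face selectivity alone. It sets out from 2. The hydrogenation mixture is separated by chromatography, and the cis alcohol (4S,6R)-4-hydroxy-2,2,6-trimethylcyclohexan-1-one F4 is inverted at C4 by Mitsunobu esterification (4-nitrobenzoic acid, PPh3, DIAD, THF) to (1R,3R)-3,5,5-trimethyl-4-oxocyclohexyl 4-nitrobenzoate F5. Methanolysis of F5 (K2CO3, MeOH) comes back to the route at 3. Epimerisation at C6 during methanolysis would be harmless, because C4 is already fixed and C6 is given up in step 4.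

**Further compounds**

F1 | step 14 | (3R)-β-cryptoxanthin, all-E | O[C@@H]1CC(C)=C(/C=C/C(C)=C/C=C/C(C)=C/C=C/C=C(C)/C=C/C=C(C)/C=C/C2=C(C)CCCC2(C)C)C(C)(C)C1
F2 | step 8 | (2E,4E)-5-[(4R)-4-[(tert-butyldimethylsilyl)oxy]-2,6,6-trimethylcyclohex-1-en-1-yl]-3-methylpenta-2,4-dien-1-ol | CC(C)(C)[Si](C)(C)O[C@@H]1CC(C)=C(/C=C/C(C)=C/CO)C(C)(C)C1
F3 | step 8 | (2E,4E)-5-[(4R)-4-[(tert-butyldimethylsilyl)oxy]-2,6,6-trimethylcyclohex-1-en-1-yl]-3-methylpenta-2,4-dienal | CC(C)(C)[Si](C)(C)O[C@@H]1CC(C)=C(/C=C/C(C)=C/C=O)C(C)(C)C1
F4 | step 2 | (4S,6R)-4-hydroxy-2,2,6-trimethylcyclohexan-1-one (cis-actinol) | O[C@H]1C[C@@H](C)C(=O)C(C)(C)C1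
F5 | step 2 | (1R,3R)-3,5,5-trimethyl-4-oxocyclohexyl 4-nitrobenzoate | O=C(O[C@@H]1C[C@@H](C)C(=O)C(C)(C)C1)c1ccc(cc1)[N+](=O)[O-]
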